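**Retrosynthetic overview** (eudesmane numbering: C3 carries the isobutyrate, C4=C5, C7 carries the acrylate, C8 the acetate, C10 is quaternary)
1. Target 15 ⇐ diketone 12: hydride reduction sets C3 and C8 under control of the axial C10 methyl, then two acylations.
2. Ring B (second ring) ⇐ C6–C7 bond: bromine-atom radical chain, H-abstraction at the enone γ-methyl and 6-exo SH2′ closure onto allylic bromide 11; this regenerates the acrylate and sets C7.
3. C7–C8 bond ⇐ acyl radical from aldehyde 7 plus methyl 2-(bromomethyl)acrylate 8.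
4. Ring A (first ring) with C10 ⇐ catalytic enantioselective Diels–Alder of siloxydiene 2 with methacrolein 3, then Saegusa oxidation and one-carbon homologation.

Assumption: the sense of induction in step 2 is taken from Corey's pre-transition-state model for α-substituted acroleins; the catalyst antipode that gives (1S)-4 is the one used (written here as the (S)-prolinol-derived catalyst).

**Step 1**
Reactants: 1 (E)-3-methylpent-3-en-2-one
Product: 2 (E)-2-(tert-butyldimethylsilyloxy)-3-methylpenta-1,3-diene
Conditions: LDA, THF, −78 °C; TBSCl, DMPU, −78 °C → rt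
Reagents that add atoms: tert-butyldimethylsilyl chloride CC(C)(C)[Si](C)(C)Cl
Why: Kinetic α′-deprotonation of the methyl ketone and O-silylation (silyl enol ether formation) give the cross-conjugated 2-siloxy diene without touching the E-alkene.

**Step 2**
Reactants: 2 (E)-2-(tert-butyldimethylsilyloxy)-3-methylpenta-1,3-diene; 3 methacrolein (2-methylprop-2-enal)
Product: 4 (1S)-4-(tert-butyldimethylsilyloxy)-1,2,3-trimethylcyclohex-3-ene-1-carbaldehyde (C2 epimers)
Conditions: (S)-o-tolyl-oxazaborolidine·HNTf2 (Corey catalyst, 10 mol %), CH2Cl2, −78 °C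
Reagents that add atoms: none
Why: Oxazaborolidinium-catalysed enantioselective Diels–Alder reaction in which the 2-siloxy group ("para") and the terminal methyl ("ortho") both place the aldehyde-bearing carbon next to the methyl-bearing diene terminus, and the catalyst-bound s-trans enal is attacked on one face only, which sets the quaternary stereocentre C10 (C5 forms as an epimer mixture and is erased in step 3).

**Step 3**
Reactants: 4 (1S)-4-(tert-butyldimethylsilyloxy)-1,2,3-trimethylcyclohex-3-ene-1-carbaldehyde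
Product: 5 (1S)-1,2,3-trimethyl-4-oxocyclohex-2-ene-1-carbaldehyde
Conditions: Pd(OAc)2 (10 mol %), O2 (1 atm), DMSO, 40 °C
Reagents that add atoms: none
Why: Saegusa–Ito oxidation: the palladium enolate at C4 undergoes β-hydride elimination with the ring hydrogen at C5, which gives the tetrasubstituted C4=C5 enone, removes the unwanted C5 stereocentre and leaves the aldehyde and C10 untouched.

**Step 4**
Reactants: 5 (1S)-1,2,3-trimethyl-4-oxocyclohex-2-ene-1-carbaldehyde
Product: 7 2-[(1R)-1,2,3-trimethyl-4-oxocyclohex-2-en-1-yl]acetaldehyde, via methyl enol ether 6 (not isolated)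
Conditions: MeOCH2PPh3Cl, KHMDS, THF, −78 → 0 °C; then 2 M HCl, THF, rt
Reagents that add atoms: (methoxymethyl)triphenylphosphonium chloride COC[P+](c1ccccc1)(c1ccccc1)c1ccccc1.[Cl-]; water O
Why: Wittig methoxymethylenation is much faster at the aldehyde than at the hindered tetrasubstituted enone carbonyl, and acid hydrolysis of the enol ether gives the one-carbon-homologated aldehyde (C9 becomes CH2, the new carbon C8 is the aldehyde) without affecting C10.

**Step 5**
Reactants: 7 2-[(1R)-1,2,3-trimethyl-4-oxocyclohex-2-en-1-yl]acetaldehyde; 8 methyl 2-(bromomethyl)prop-2-enoate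
Product: 9 methyl 2-methylidene-4-oxo-5-[(1R)-1,2,3-trimethyl-4-oxocyclohex-2-en-1-yl]pentanoate
Conditions: (n-Bu4N)4W10O32 (2 mol %), NaHCO3, MeCN, hν 390 nm, rt
Reagents that add atoms: none
Why: Decatungstate hydrogen-atom abstraction from the aldehyde C–H gives a primary acyl radical (no decarbonylation) that adds to the CH2 terminus of 8, and the adduct radical expels a bromine atom (radical allyl transfer, SH2′), which forms the C7–C8 bond and regenerates the acrylate; NaHCO3 takes up HBr so that the β,γ-unsaturated ketone does not isomerise.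

**Step 6**
Reactants: 9 methyl 2-methylidene-4-oxo-5-[(1R)-1,2,3-trimethyl-4-oxocyclohex-2-en-1-yl]pentanoate
Product: 11 methyl 2-(bromomethyl)-4-oxo-5-[(1R)-1,2,3-trimethyl-4-oxocyclohex-2-en-1-yl]pent-2-enoate (E/Z mixture), via alpha-bromo ketone 10 (not isolated)
Conditions: NBS (1.05 equiv), TsOH·H2O (10 mol %), CH2Cl2, 0 °C; then LiBr (20 mol %), acetone, rt
Reagents that add atoms: N-bromosuccinimide O=C1CCC(=O)N1Br
Why: Acid-catalysed α-bromination takes place through the cross-conjugated dienol of the doubly activated C8 ketone (the ring enone enolises far more slowly), and bromide-catalysed allylic 1,3-transposition (SN2′) moves bromine to C13 to give the conjugated allylic bromide, the thermodynamic isomer.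

**Step 7**
Reactants: 11 methyl 2-(bromomethyl)-4-oxo-5-[(1R)-1,2,3-trimethyl-4-oxocyclohex-2-en-1-yl]pent-2-enoate
Product: 12 methyl 2-[(2R,4aR)-4a,8-dimethyl-3,7-dioxo-1,2,3,4,4a,5,6,7-octahydronaphthalen-2-yl]prop-2-enoate
Conditions: di-tert-butyl hyponitrite (10 mol %), 1,2-epoxybutane (5 equiv), PhH (0.01 M), 60 °C
Reagents that add atoms: none
Why: Proposed new method: a bromine atom abstracts hydrogen from the enone γ-methyl (C6, the weakest C–H, as in Wohl–Ziegler γ-bromination), the resulting dienyl radical closes 6-exo-trig onto C7 of the very electron-poor ene-dione through a chair-like transition state with the ester-bearing carbon equatorial (7β, cis to the axial C10 methyl, also the thermodynamic epimer next to the C8 ketone), and β-scission of the C13–Br bond regenerates the acrylate and the chain-carrying bromine atom while the epoxide traps HBr; the closest known reaction is the radical-chain C–H allylation of toluene-type hydrocarbons with 2-(bromomethyl)acrylates (SH2′ allyl transfer carried by Br•), used here intramolecularly.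

**Step 8**
Reactants: 12 methyl 2-[(2R,4aR)-4a,8-dimethyl-3,7-dioxo-1,2,3,4,4a,5,6,7-octahydronaphthalen-2-yl]prop-2-enoate
Product: 13 methyl 2-[(2R,3R,4aR,7S)-3,7-dihydroxy-4a,8-dimethyl-1,2,3,4,4a,5,6,7-octahydronaphthalen-2-yl]prop-2-enoate
Conditions: NaBH4, CeCl3·7H2O, MeOH, −78 → −40 °C
Reagents that add atoms: none
Why: Luche 1,2-reduction: at C3 hydride adds from the α-face opposite the pseudo-axial C10 methyl (3β-alcohol, as with steroidal 4-en-3-ones), at C8 the axial trajectory is blocked by the syn-axial C10 methyl so that equatorial delivery gives the axial 8β-alcohol cis to the C7 substituent, and the acrylate is not reduced under these conditions.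

**Step 9**
Reactants: 13 methyl 2-[(2R,3R,4aR,7S)-3,7-dihydroxy-4a,8-dimethyl-1,2,3,4,4a,5,6,7-octahydronaphthalen-2-yl]prop-2-enoate
Product: 15 methyl 2-[(2R,3R,4aR,7S)-3-acetoxy-4a,8-dimethyl-7-(2-methylpropanoyloxy)-1,2,3,4,4a,5,6,7-octahydronaphthalen-2-yl]prop-2-enoate, via mono-isobutyrate 14 (not isolated)
Conditions: i-PrCOCl (1.05 equiv), pyridine, CH2Cl2, −20 °C; then Ac2O (5 equiv), DMAP (20 mol %), rt
Reagents that add atoms: isobutyryl chloride CC(C)C(Cl)=O; acetic anhydride CC(=O)OC(C)=O
Why: Chemoselective esterification: the unhindered pseudo-equatorial allylic 3-OH is acylated first by one equivalent of isobutyryl chloride, and the hindered axial 8-OH is then acetylated under DMAP catalysis faster than it can lactonise onto the methyl ester; no stereocentre is touched.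

**Compound list**
1 | (E)-3-methylpent-3-en-2-one | C/C=C(\C)C(C)=O | starting material
2 | (E)-2-(tert-butyldimethylsilyloxy)-3-methylpenta-1,3-diene | C=C(O[Si](C)(C)C(C)(C)C)/C(C)=C/C | intermediate
3 | methacrolein (2-methylprop-2-enal) | CC(=C)C=O | starting material
4 | (1S)-4-(tert-butyldimethylsilyloxy)-1,2,3-trimethylcyclohex-3-ene-1-carbaldehyde (C2 epimers) | CC1C(C)=C(O[Si](C)(C)C(C)(C)C)CC[C@]1(C)C=O | intermediate
5 | (1S)-1,2,3-trimethyl-4-oxocyclohex-2-ene-1-carbaldehyde | CC1=C(C)C(=O)CC[C@]1(C)C=O | intermediate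
6 | (4R)-4-(2-methoxyethenyl)-2,3,4-trimethylcyclohex-2-en-1-one (E/Z) | CC1=C(C)C(=O)CC[C@]1(C)C=COC | intermediate (not isolated)
7 | 2-[(1R)-1,2,3-trimethyl-4-oxocyclohex-2-en-1-yl]acetaldehyde | CC1=C(C)C(=O)CC[C@]1(C)CC=O | intermediate
8 | methyl 2-(bromomethyl)prop-2-enoate | C=C(CBr)C(=O)OC | starting material
9 | methyl 2-methylidene-4-oxo-5-[(1R)-1,2,3-trimethyl-4-oxocyclohex-2-en-1-yl]pentanoate | CC1=C(C)C(=O)CC[C@]1(C)CC(=O)CC(=C)C(=O)OC | intermediate
10 | methyl 3-bromo-2-methylidene-4-oxo-5-[(1R)-1,2,3-trimethyl-4-oxocyclohex-2-en-1-yl]pentanoate (C3 epimers) | CC1=C(C)C(=O)CC[C@]1(C)CC(=O)C(Br)C(=C)C(=O)OC | intermediate (not isolated)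
11 | methyl 2-(bromomethyl)-4-oxo-5-[(1R)-1,2,3-trimethyl-4-oxocyclohex-2-en-1-yl]pent-2-enoate (E/Z) | CC1=C(C)C(=O)CC[C@]1(C)CC(=O)C=C(CBr)C(=O)OC | intermediate
12 | methyl 2-[(2R,4aR)-4a,8-dimethyl-3,7-dioxo-1,2,3,4,4a,5,6,7-octahydronaphthalen-2-yl]prop-2-enoate | C=C(C(=O)OC)[C@H]1CC2=C(C)C(=O)CC[C@]2(C)CC1=O | intermediate
13 | methyl 2-[(2R,3R,4aR,7S)-3,7-dihydroxy-4a,8-dimethyl-1,2,3,4,4a,5,6,7-octahydronaphthalen-2-yl]prop-2-enoate | C=C(C(=O)OC)[C@H]1CC2=C(C)[C@@H](O)CC[C@]2(C)C[C@H]1O | intermediate
14 | methyl 2-[(2R,3R,4aR,7S)-3-hydroxy-4a,8-dimethyl-7-(2-methylpropanoyloxy)-1,2,3,4,4a,5,6,7-octahydronaphthalen-2-yl]prop-2-enoate | C=C(C(=O)OC)[C@H]1CC2=C(C)[C@@H](OC(=O)C(C)C)CC[C@]2(C)C[C@H]1O | intermediate (not isolated)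
15 | methyl 2-[(2R,3R,4aR,7S)-3-acetoxy-4a,8-dimethyl-7-(2-methylpropanoyloxy)-1,2,3,4,4a,5,6,7-octahydronaphthalen-2-yl]prop-2-enoate | C=C(C(=O)OC)[C@H]1CC2=C(C)[C@@H](OC(=O)C(C)C)CC[C@]2(C)C[C@H]1OC(C)=O | target

**Total step count:** 9. **Longest linear sequence:** 9 steps (1 → 15).

**Steps most likely to fail**

Step 7 (radical-chain ring closure). The dienyl radical is not nucleophilic and the acceptor is electron-poor, so the addition may be slow; closure through the C4 terminus (bicyclo[2.2.2]octane) and abstraction of the new C7–H in 12 can compete. Fallback: starting from 11, the ring is closed ionically. Cs2CO3 in MeCN at 0 °C generates the extended (γ) dienolate of the ring enone, which displaces bromide by intramolecular vinylogous SN2′ attack of C6 on C7; the α-mode would need a bicyclo[2.2.2]octane with two adjacent quaternary carbons. The route is rejoined at 12, and no new compound is made (F0).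

Step 5 (acyl-radical allyl transfer). Product 9 has a weak C7–H that can be allylated again, and HBr can isomerise the β,γ-unsaturated ketone. Fallback: starting from 7 and 8, a polar Barbier allylation (In powder, THF/H2O, rt) gives the homoallylic alcohol methyl 4-hydroxy-2-methylidene-5-[(1R)-1,2,3-trimethyl-4-oxocyclohex-2-en-1-yl]pentanoate F1 (C4 epimers). Dess–Martin periodinane (NaHCO3, CH2Cl2, 0 °C) then oxidises it to 9, where the route is rejoined.

Step 8 (double reduction). NaBH4 may give only moderate selectivity at C8, and the 8β-alkoxide can lactonise onto the ester. Fallback: starting from 12, the two carbonyls are handled one at a time. LiAlH(Ot-Bu)3 (THF, −78 °C) reduces only the non-conjugated C8 ketone by equatorial delivery, and the aluminium alkoxide is acetylated in the same flask (Ac2O, DMAP) to give methyl 2-[(2R,3R,4aR)-3-acetoxy-4a,8-dimethyl-7-oxo-1,2,3,4,4a,5,6,7-octahydronaphthalen-2-yl]prop-2-enoate F2. Luche reduction (NaBH4, CeCl3·7H2O, MeOH, −78 °C) gives methyl 2-[(2R,3R,4aR,7S)-3-acetoxy-7-hydroxy-4a,8-dimethyl-1,2,3,4,4a,5,6,7-octahydronaphthalen-2-yl]prop-2-enoate F3. Isobutyryl chloride, pyridine and DMAP (CH2Cl2, 0 °C) then give 15, where the route ends.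

**Further compounds**
F0 | step 7 | none | none
F1 | step 5 | methyl 4-hydroxy-2-methylidene-5-[(1R)-1,2,3-trimethyl-4-oxocyclohex-2-en-1-yl]pentanoate (C4 epimers) | CC1=C(C)C(=O)CC[C@]1(C)CC(O)CC(=C)C(=O)OC
F2 | step 8 | methyl 2-[(2R,3R,4aR)-3-acetoxy-4a,8-dimethyl-7-oxo-1,2,3,4,4a,5,6,7-octahydronaphthalen-2-yl]prop-2-enoate | C=C(C(=O)OC)[C@H]1CC2=C(C)C(=O)CC[C@]2(C)C[C@H]1OC(C)=O
F3 | step 8 | methyl 2-[(2R,3R,4aR,7S)-3-acetoxy-7-hydroxy-4a,8-dimethyl-1,2,3,4,4a,5,6,7-octahydronaphthalen-2-yl]prop-2-enoate | C=C(C(=O)OC)[C@H]1CC2=C(C)[C@@H](O)CC[C@]2(C)C[C@H]1OC(C)=O
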